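**Retrosynthetic overview**

1. The target is a 2,2-disubstituted chroman (numbering O1, C2, C3, C4, C4a, C5–C8, C8a) with (S)-C2, OMe at C5, CH2O-palmitoyl at C7 and CHO at C8. C2, C3, C4, the methyl group and the whole side chain come from (R)-linalool, whose carbinol C–O bond is never broken.
2. Enabling feature: C4a lies between the two oxygen-bearing ring carbons C8a (O1) and C5 (OMe). Before the benzene ring exists, O1–C8a=C4a–C5(=O) is a β-alkoxy enone whose α-carbon C4a can be iodinated and cross-coupled.
3. First ring (dihydropyran O1–C2–C3–C4–C4a=C8a): hydroboration of the linalool vinyl group and intramolecular B-alkyl Suzuki–Miyaura coupling close it at C4–C4a.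
4. Second ring (benzene C4a–C5–C6–C7–C8–C8a): the acetyl group becomes a 2-silyloxy diene. Diels–Alder reaction with 4-oxobut-2-ynyl palmitate (bonds C6–C7 and C8–C8a) and dehydrogenation place CHO at C8 and CH2O-palmitoyl at C7 by polarity alone.
5. End game: O-methylation at C5, then the prenyl terminus is taken to the enone by hydroxyselenation, selenoxide elimination and oxidative 1,3-transposition.

Key step: step 3

Remark: commercial (R)-(−)-linalool is taken as enantiomerically pure, and chroman numbering is used for every intermediate, also before the benzene ring exists.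

**Route**

Step 1
Reactants: 1 (R)-(−)-linalool, (3R)-3,7-dimethylocta-1,6-dien-3-ol; 2 but-3-yn-2-one
Product: 3 (3E)-4-{[(3R)-3,7-dimethylocta-1,6-dien-3-yl]oxy}but-3-en-2-one
Conditions: PMe3 (10 mol %), CH2Cl2, 0 °C → rt, slow addition of 2 (1.3 equiv)
Reagents that add atoms: none
Why: Phosphine-catalysed oxa-Michael addition of the tertiary alcohol to the terminal ynone should give the (E)-β-alkoxy enone without touching the carbinol C–O bond, so the configuration of 1 is carried unchanged; the mixture is kept at or below room temperature because 3 is an allyl vinyl ether that would undergo Claisen rearrangement on heating.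

Step 2
Reactants: 3 (3E)-4-{[(3R)-3,7-dimethylocta-1,6-dien-3-yl]oxy}but-3-en-2-one
Product: 4 (3Z)-4-{[(3R)-3,7-dimethylocta-1,6-dien-3-yl]oxy}-3-iodobut-3-en-2-one
Conditions: I2 (1.5 equiv), pyridine (3 equiv), CH2Cl2, 0 °C → rt, dark; aqueous Na2S2O3 work-up
Reagents that add atoms: iodine, II
Why: Electrophilic α-iodination of a vinylogous ester (the iodine–pyridine conditions used for α-iodination of enones) should attack the enol-ether carbon C4a and, after loss of the C8a proton, return the push–pull alkene with iodine cis to the ether oxygen (Z), the geometry the ring closure needs; the isolated alkenes form iodonium ions only reversibly because no nucleophile is added.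

Step 3
Reactants: 4 (3Z)-4-{[(3R)-3,7-dimethylocta-1,6-dien-3-yl]oxy}-3-iodobut-3-en-2-one
Product: 6 1-[(2R)-2-methyl-2-(4-methylpent-3-en-1-yl)-3,4-dihydro-2H-pyran-5-yl]ethan-1-one, via B-alkyl-9-BBN borane 5 (not isolated)
Conditions: 9-BBN dimer (0.55 equiv), THF, 0 °C → rt; then PdCl2(dppf) (5 mol %), AsPh3 (10 mol %), K3PO4 (3 M aq), DMF/THF, rt → 50 °C, 0.02 M
Reagents that add atoms: none
Why: 9-BBN adds to the only monosubstituted alkene with boron on the terminal carbon C4, and after oxidative addition of zerovalent palladium into the C4a–I bond the hydroxide-activated B-alkyl group is transferred within the same molecule and C(sp3)–C(sp2) reductive elimination forms C4–C4a. The closest known reaction type is the intramolecular B-alkyl Suzuki–Miyaura coupling of ω-boryl alkenyl halides, together with the intermolecular coupling of α-iodo enones and of (Z)-2-iodo-3-alkoxyacrylates with B-alkyl-9-BBN reagents. The one ring that closes is the six-membered dihydropyran O1–C2–C3–C4–C4a=C8a, formed by reductive elimination from a seven-membered palladacycle with the C4a=C8a double bond left inside the ring. No stereocenter is formed and no bond to C2 is made or broken, so the linalool configuration is kept. The step needs chemoselective hydroboration, which the substrate secures because the vinyl group is the only unhindered terminal alkene (the trisubstituted alkene reacts far more slowly with 9-BBN) and the carbonyl is a deactivated vinylogous-ester carbonyl, and it needs ring closure instead of oligomerization or β-hydride elimination, which is secured by the (Z)-geometry that holds iodine on the same side as O1, the geminal substitution at C2, the dppf ligand and dilution. The vinyl group is consumed before palladium is added, so the Claisen and allylic-ionization pathways of 4 are closed.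

Step 4
Reactants: 6 1-[(2R)-2-methyl-2-(4-methylpent-3-en-1-yl)-3,4-dihydro-2H-pyran-5-yl]ethan-1-one
Product: 7 tert-butyl(dimethyl)({1-[(2R)-2-methyl-2-(4-methylpent-3-en-1-yl)-3,4-dihydro-2H-pyran-5-yl]ethenyl}oxy)silane
Conditions: TBSOTf (1.2 equiv), Et3N (2 equiv), Et2O, −78 → 0 °C
Reagents that add atoms: tert-butyldimethylsilyl trifluoromethanesulfonate, CC(C)(C)[Si](C)(C)OS(=O)(=O)C(F)(F)F
Why: Silyl triflate/amine enol silylation of the methyl ketone can only enolize toward the methyl group (C4a carries no hydrogen) and should give the 1-alkoxy-3-silyloxy-1,3-diene with the ring oxygen held on the outside of the diene.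

Step 5
Reactants: 8 but-2-yne-1,4-diol; 9 hexadecanoyl chloride (palmitoyl chloride)
Product: 10 4-hydroxybut-2-yn-1-yl hexadecanoate
Conditions: 8 (4 equiv), pyridine (1.2 equiv), DMAP (5 mol %), THF, 0 °C → rt, 9 added dropwise
Reagents that add atoms: none
Why: Acylation (nucleophilic acyl substitution) of an excess of the symmetrical diol should give the monoester statistically, and the unchanged diol is removed with water.

Step 6
Reactants: 10 4-hydroxybut-2-yn-1-yl hexadecanoate
Product: 11 4-oxobut-2-yn-1-yl hexadecanoate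
Conditions: MnO2 (activated, excess), CH2Cl2, rt
Reagents that add atoms: none
Why: MnO2 oxidation of a propargylic alcohol should stop at the ynal under neutral conditions that leave the ester alone.

Step 7
Reactants: 7 tert-butyl(dimethyl)({1-[(2R)-2-methyl-2-(4-methylpent-3-en-1-yl)-3,4-dihydro-2H-pyran-5-yl]ethenyl}oxy)silane; 11 4-oxobut-2-yn-1-yl hexadecanoate
Product: 13 [(2R)-5-{[tert-butyl(dimethyl)silyl]oxy}-8-formyl-2-methyl-2-(4-methylpent-3-en-1-yl)-3,4-dihydro-2H-chromen-7-yl]methyl hexadecanoate, via cyclohexa-1,4-diene cycloadduct 12 (not isolated)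
Conditions: 11 (1.2 equiv), toluene, 0 °C → rt; then DDQ (1.1 equiv), solid NaHCO3, 0 °C
Reagents that add atoms: none
Why: In this normal-electron-demand Diels–Alder reaction the nucleophilic terminal CH2 of the doubly donor-substituted diene (C6) should bond to the β-carbon of the ynal (C7, carrying CH2O-palmitoyl) and C8a to the α-carbon (C8, carrying CHO), and DDQ should then remove hydride from the doubly allylic, oxygen-bearing C8a–H so that the ring aromatizes by dehydrogenation with the ring oxygen kept; the transient C8a stereocenter disappears.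

Step 8
Reactants: 13 [(2R)-5-{[tert-butyl(dimethyl)silyl]oxy}-8-formyl-2-methyl-2-(4-methylpent-3-en-1-yl)-3,4-dihydro-2H-chromen-7-yl]methyl hexadecanoate
Product: 15 [(2R)-8-formyl-5-methoxy-2-methyl-2-(4-methylpent-3-en-1-yl)-3,4-dihydro-2H-chromen-7-yl]methyl hexadecanoate, via caesium phenoxide 14 (not isolated)
Conditions: CsF (1.5 equiv), MeI (3 equiv), DMF, 0 °C → rt
Reagents that add atoms: iodomethane, CI
Why: Fluoride should cleave the aryl silyl ether para to the formyl group and the phenoxide is O-methylated in the same flask (Williamson ether synthesis) under conditions too mild to harm the ester or the aldehyde.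

Step 9
Reactants: 15 [(2R)-8-formyl-5-methoxy-2-methyl-2-(4-methylpent-3-en-1-yl)-3,4-dihydro-2H-chromen-7-yl]methyl hexadecanoate
Product: 16 [(2S)-8-formyl-2-[4-hydroxy-4-methyl-3-(phenylselanyl)pentyl]-5-methoxy-2-methyl-3,4-dihydro-2H-chromen-7-yl]methyl hexadecanoate (both epimers at the selenium-bearing carbon)
Conditions: N-(phenylselanyl)phthalimide (1.2 equiv), H2O (3 equiv), camphorsulfonic acid (10 mol %), CH2Cl2, rt
Reagents that add atoms: N-(phenylselanyl)phthalimide, O=C1N([Se]c2ccccc2)C(=O)c2ccccc12; water, O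
Why: In this electrophilic hydroxyselenation the selenium electrophile should add to the most electron-rich (trisubstituted) alkene and water opens the seleniranium ion at the tertiary carbon (Markovnikov); the new selenium-bearing stereocenter is formed without control and is removed in step 10.

Step 10
Reactants: 16 [(2S)-8-formyl-2-[4-hydroxy-4-methyl-3-(phenylselanyl)pentyl]-5-methoxy-2-methyl-3,4-dihydro-2H-chromen-7-yl]methyl hexadecanoate
Product: 18 [(2S)-8-formyl-2-[(2E)-4-hydroxy-4-methylpent-2-en-1-yl]-5-methoxy-2-methyl-3,4-dihydro-2H-chromen-7-yl]methyl hexadecanoate, via selenoxide 17 (not isolated)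
Conditions: NaIO4 (2 equiv), NaHCO3, THF/H2O, 0 °C → rt
Reagents that add atoms: none
Why: Oxidation to the selenoxide and selenoxide syn-elimination can only take a hydrogen from the CH2 group on the side away from the carbinol carbon and should give the (E)-configured tertiary allylic alcohol; periodate is chosen because it does not oxidize the aryl aldehyde.

Step 11
Reactants: 18 [(2S)-8-formyl-2-[(2E)-4-hydroxy-4-methylpent-2-en-1-yl]-5-methoxy-2-methyl-3,4-dihydro-2H-chromen-7-yl]methyl hexadecanoate
Product: 19 [(2S)-8-formyl-5-methoxy-2-methyl-2-(4-methyl-2-oxopent-3-en-1-yl)-3,4-dihydro-2H-chromen-7-yl]methyl hexadecanoate (target, CNP0228756.1)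
Conditions: pyridinium chlorochromate [C5H5NH][CrO3Cl] (3 equiv), 4 Å molecular sieves, CH2Cl2, rt
Reagents that add atoms: none
Why: In the Babler–Dauben oxidative 1,3-transposition the chromate ester of the tertiary allylic alcohol should shift by [3,3]-sigmatropic rearrangement to the secondary allylic chromate, which is oxidized to the β,β-dimethyl enone; the C2 stereocenter is remote and untouched.

**Compound list**

1 | (R)-(−)-linalool, (3R)-3,7-dimethylocta-1,6-dien-3-ol | C=C[C@](C)(O)CCC=C(C)C | starting material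
2 | but-3-yn-2-one | CC(=O)C#C | starting material
3 | (3E)-4-{[(3R)-3,7-dimethylocta-1,6-dien-3-yl]oxy}but-3-en-2-one | CC(=O)/C=C/O[C@](C)(CCC=C(C)C)C=C | intermediate
4 | (3Z)-4-{[(3R)-3,7-dimethylocta-1,6-dien-3-yl]oxy}-3-iodobut-3-en-2-one | CC(=O)/C(I)=C/O[C@](C)(CCC=C(C)C)C=C | intermediate
5 | (3Z)-4-{[(3S)-1-(9-borabicyclo[3.3.1]nonan-9-yl)-3,7-dimethyloct-6-en-3-yl]oxy}-3-iodobut-3-en-2-one (same spatial arrangement as 4) | CC(=O)/C(I)=C/O[C@](C)(CCC=C(C)C)CCB1C2CCCC1CCC2 | intermediate
6 | 1-[(2R)-2-methyl-2-(4-methylpent-3-en-1-yl)-3,4-dihydro-2H-pyran-5-yl]ethan-1-one | CC(=O)C1=CO[C@](C)(CCC=C(C)C)CC1 | intermediate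
7 | tert-butyl(dimethyl)({1-[(2R)-2-methyl-2-(4-methylpent-3-en-1-yl)-3,4-dihydro-2H-pyran-5-yl]ethenyl}oxy)silane | C=C(O[Si](C)(C)C(C)(C)C)C1=CO[C@](C)(CCC=C(C)C)CC1 | intermediate
8 | but-2-yne-1,4-diol | OCC#CCO | starting material
9 | hexadecanoyl chloride (palmitoyl chloride) | CCCCCCCCCCCCCCCC(=O)Cl | starting material
10 | 4-hydroxybut-2-yn-1-yl hexadecanoate | CCCCCCCCCCCCCCCC(=O)OCC#CCO | intermediate
11 | 4-oxobut-2-yn-1-yl hexadecanoate | CCCCCCCCCCCCCCCC(=O)OCC#CC=O | intermediate
12 | [(2R)-5-{[tert-butyl(dimethyl)silyl]oxy}-8-formyl-2-methyl-2-(4-methylpent-3-en-1-yl)-3,4,6,8a-tetrahydro-2H-chromen-7-yl]methyl hexadecanoate (both epimers at C8a) | CCCCCCCCCCCCCCCC(=O)OCC1=C(C=O)C2O[C@](C)(CCC=C(C)C)CCC2=C(O[Si](C)(C)C(C)(C)C)C1 | intermediate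
13 | [(2R)-5-{[tert-butyl(dimethyl)silyl]oxy}-8-formyl-2-methyl-2-(4-methylpent-3-en-1-yl)-3,4-dihydro-2H-chromen-7-yl]methyl hexadecanoate | CCCCCCCCCCCCCCCC(=O)OCc1cc(O[Si](C)(C)C(C)(C)C)c2c(c1C=O)O[C@](C)(CCC=C(C)C)CC2 | intermediate
14 | caesium (2R)-8-formyl-7-[(hexadecanoyloxy)methyl]-2-methyl-2-(4-methylpent-3-en-1-yl)-3,4-dihydro-2H-chromen-5-olate | CCCCCCCCCCCCCCCC(=O)OCc1cc([O-])c2c(c1C=O)O[C@](C)(CCC=C(C)C)CC2.[Cs+] | intermediate
15 | [(2R)-8-formyl-5-methoxy-2-methyl-2-(4-methylpent-3-en-1-yl)-3,4-dihydro-2H-chromen-7-yl]methyl hexadecanoate | CCCCCCCCCCCCCCCC(=O)OCc1cc(OC)c2c(c1C=O)O[C@](C)(CCC=C(C)C)CC2 | intermediate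
16 | [(2S)-8-formyl-2-[4-hydroxy-4-methyl-3-(phenylselanyl)pentyl]-5-methoxy-2-methyl-3,4-dihydro-2H-chromen-7-yl]methyl hexadecanoate (both epimers at the selenium-bearing carbon) | CCCCCCCCCCCCCCCC(=O)OCc1cc(OC)c2c(c1C=O)O[C@](C)(CCC([Se]c3ccccc3)C(C)(C)O)CC2 | intermediate
17 | [(2S)-8-formyl-2-[4-hydroxy-4-methyl-3-(phenylseleninyl)pentyl]-5-methoxy-2-methyl-3,4-dihydro-2H-chromen-7-yl]methyl hexadecanoate | CCCCCCCCCCCCCCCC(=O)OCc1cc(OC)c2c(c1C=O)O[C@](C)(CCC([Se](=O)c3ccccc3)C(C)(C)O)CC2 | intermediate
18 | [(2S)-8-formyl-2-[(2E)-4-hydroxy-4-methylpent-2-en-1-yl]-5-methoxy-2-methyl-3,4-dihydro-2H-chromen-7-yl]methyl hexadecanoate | CCCCCCCCCCCCCCCC(=O)OCc1cc(OC)c2c(c1C=O)O[C@](C)(C/C=C/C(C)(C)O)CC2 | intermediate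
19 | [(2S)-8-formyl-5-methoxy-2-methyl-2-(4-methyl-2-oxopent-3-en-1-yl)-3,4-dihydro-2H-chromen-7-yl]methyl hexadecanoate | CCCCCCCCCCCCCCCC(=O)OCc1cc(OC)c2c(c1C=O)O[C@](C)(CC(=O)C=C(C)C)CC2 | target

**Step count**

Total steps: 11. Longest linear sequence: 9 (steps 1, 2, 3, 4, 7, 8, 9, 10, 11).

**Steps most likely to fail**

Step 7. The cyclohexadiene cycloadduct may aromatize by expelling the ring oxygen from C8a (1,4-elimination that opens the pyran ring) faster than it is dehydrogenated, and the ynal may oligomerize before it cycloadds. The fallback buys the benzene ring instead of building it; it sets out from 1 and comes back to the route at 15.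
- Hydroboration–oxidation of 1 (9-BBN, then NaOH/H2O2) should give (3R)-3,7-dimethyloct-6-ene-1,3-diol F1.
- Chlorination of its primary hydroxyl group (PPh3, N-chlorosuccinimide) should give (3R)-1-chloro-3,7-dimethyloct-6-en-3-ol F2.
- The potassium alkoxide of F2 (KN(SiMe3)2, THF/DMF, 0 °C) displaces fluoride from commercial 2-fluoro-4-methoxybenzaldehyde (nucleophilic aromatic substitution ortho to the formyl group) to give 2-{[(3R)-1-chloro-3,7-dimethyloct-6-en-3-yl]oxy}-4-methoxybenzaldehyde F3.
- With the aldehyde masked in the flask by lithium N-methylpiperazide, sec-butyllithium metalates the position between the two ether oxygens and the aryllithium displaces chloride. This closes the same C4–C4a bond (directed ortho-metalation followed by Parham-type cycloalkylation) and gives (2R)-5-methoxy-2-methyl-2-(4-methylpent-3-en-1-yl)-3,4-dihydro-2H-chromene-8-carbaldehyde F4.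
- A second in-flask masking with lithium N,N,N′-trimethylethylenediamide, ortho-lithiation next to the masked formyl group (n-butyllithium) and quenching with paraformaldehyde should give (2R)-7-(hydroxymethyl)-5-methoxy-2-methyl-2-(4-methylpent-3-en-1-yl)-3,4-dihydro-2H-chromene-8-carbaldehyde F5.
- Acylation of F5 with 9 (pyridine, DMAP) gives 15.

Step 3. 9-BBN may reduce the carbonyl group of the iodo-enone in competition with hydroboration of the vinyl group, and a slow transmetalation would leave room for β-hydride elimination. The fallback accepts the reduction and repairs it; it sets out from 4 and comes back at 6.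
- An excess of 9-BBN (2.3 equiv) hydroborates the vinyl group and reduces the carbonyl on purpose, giving in the flask 9-{[(3Z)-4-{[(3S)-1-(9-borabicyclo[3.3.1]nonan-9-yl)-3,7-dimethyloct-6-en-3-yl]oxy}-3-iodobut-3-en-2-yl]oxy}-9-borabicyclo[3.3.1]nonane F6.
- The same palladium-catalysed ring closure and hydrolytic work-up should give 1-[(2R)-2-methyl-2-(4-methylpent-3-en-1-yl)-3,4-dihydro-2H-pyran-5-yl]ethan-1-ol F7 (both carbinol epimers).
- MnO2 oxidation of this allylic alcohol returns 6.

Step 1. The hindered tertiary allylic alcohol may add so slowly that the ynone oligomerizes under phosphine catalysis, and warming to force the addition would start the Claisen rearrangement of the product. The fallback replaces the catalysed addition to the alkyne by an addition–elimination; it sets out from 1 and comes back at 3. The potassium alkoxide of 1 (KH, THF, 0 °C) displaces chloride from the known reagent (E)-4-chlorobut-3-en-2-one (nucleophilic vinylic substitution with retention of the E geometry). No new compound is made on the way.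

**Further compounds**

F1 | step 7 | (3R)-3,7-dimethyloct-6-ene-1,3-diol | O[C@](C)(CCC=C(C)C)CCO
F2 | step 7 | (3R)-1-chloro-3,7-dimethyloct-6-en-3-ol | O[C@](C)(CCC=C(C)C)CCCl
F3 | step 7 | 2-{[(3R)-1-chloro-3,7-dimethyloct-6-en-3-yl]oxy}-4-methoxybenzaldehyde | COc1ccc(C=O)c(O[C@](C)(CCC=C(C)C)CCCl)c1
F4 | step 7 | (2R)-5-methoxy-2-methyl-2-(4-methylpent-3-en-1-yl)-3,4-dihydro-2H-chromene-8-carbaldehyde | O=Cc1ccc(OC)c2c1O[C@](C)(CCC=C(C)C)CC2
F5 | step 7 | (2R)-7-(hydroxymethyl)-5-methoxy-2-methyl-2-(4-methylpent-3-en-1-yl)-3,4-dihydro-2H-chromene-8-carbaldehyde | O=Cc1c(CO)cc(OC)c2c1O[C@](C)(CCC=C(C)C)CC2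
F6 | step 3 | 9-{[(3Z)-4-{[(3S)-1-(9-borabicyclo[3.3.1]nonan-9-yl)-3,7-dimethyloct-6-en-3-yl]oxy}-3-iodobut-3-en-2-yl]oxy}-9-borabicyclo[3.3.1]nonane | CC(OB1C2CCCC1CCC2)/C(I)=C/O[C@](C)(CCC=C(C)C)CCB1C2CCCC1CCC2
F7 | step 3 | 1-[(2R)-2-methyl-2-(4-methylpent-3-en-1-yl)-3,4-dihydro-2H-pyran-5-yl]ethan-1-ol | CC(O)C1=CO[C@](C)(CCC=C(C)C)CC1
F0 | step 1 | none | none
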